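Per millimolar of catalyst charged: that is the unit in which to read the red flask, where a single-handed free catalyst and reagent work on a racemic substrate, and where you must say what stands at the asked time and whether any remedy pays.

| setting | red | ochre | flask |
|---|---|---|---|
| left-handed substrate | 10 mM | 20 mM | 10 mM |
| right-handed substrate | 10 mM | 20 mM | 10 mM |
| reagent | 2 equiv | 2 equiv | 2.00 equiv |
| free catalyst | 0.1 mol% | 0.1 mol% | 0.1 mol% |
| temperature | 20 °C | 15 °C | 20 °C |
| remark | the very flask that is asked about, followed so far | run made earlier |  |
| time |  |  | 8.0 d |

- red (time / d: left-handed product / %, left-handed substrate / %): 0.333: 11, 44; 0.833: 17, 37; 1.67: 25, 32; 2.50: 31, 25; 4.00: 28, 23; 5.00: 36, 21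
- ochre (time / d: left-handed product / %, left-handed substrate / %): 0.500: 21, 32; 0.833: 31, 26; 1.25: 36, 21; 2.00: 39, 9; 4.00: 51, 9; 6.00: 48, 7

(scatter of a reading: 2 percentage points)

* left-handed product, in percent of the left-handed substrate and right-handed substrate together first charged, at 8.0 d
* the remedy with the largest gain of left-handed product, or "none" below 2 percentage points (oak / ash / larch / cedar / maple / none)
* left-handed product present, with what was taken out counted in, in percent of the left-handed substrate and right-handed substrate together first charged, after cedar
* left-handed product present, with what was taken out counted in, in percent of the left-handed substrate and right-handed substrate together first charged, after maple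

- oak: at 8.0 d add reagent, 50.0% of the amount charged, then wait 4.0 d
- ash: change nothing and wait 4.0 d more
- larch: at 8.0 d raise the temperature by 10 K, then wait 4.0 d
- cedar: at 8.0 d take out 90% of the left-handed product then present, then wait 4.0 d
- maple: at 8.0 d add free catalyst, 50.0% of the amount charged, then wait 4.0 d

- free catalyst is single-handed; left-handed substrate and right-handed substrate are mirror images of each other, charged as a racemate, each of them at the stated concentration
- left-handed product taken out counts as made
- additions bring no volume worth counting

Both runs flatten, and the question is what sets the height of the flat part. Take right-handed substrate equal to left-handed substrate, so that the last two left-handed readings added together estimate the share of the racemate unreacted. Now suppose the catalyst is lost at a pace tied to turnover in such a way that each millimolar of it lowers the logarithm of the substrate by a fixed step. Then the natural logarithm of substrate charged over substrate left, divided by catalyst charged, should come out alike from two independent runs, apart from what their different temperatures do to it. Red, with 0.0100 mM of catalyst, gives 82.1 /mM, and ochre gives 91.6 /mM. Ochre's logarithm is thus twice red's, for twice the catalyst. The ochre figure hangs on readings of 9% and 7% with a scatter of 2 percentage points, and ochre ran colder, so I do not read the gap as a disagreement. Their mean, 86.9 /mM, is a reading that I call the catalyst's reach: the natural logarithm of substrate charged over substrate left, per millimolar of catalyst charged.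

For the red flask I reckon from the reach that 42.0% of the racemate stays unreacted. The last three red readings put 58.6% of what was lost into left-handed product, so I reckon 34.0% at the asked time. Reagent was charged equal to the racemate, so on one reagent per substrate it should stand near 42.0% of its own charge at that point. On my supposition the reach belongs to the catalyst charged, so I expect oak, ash, larch and cedar each to gain less than 2 points. Maple buys new reach: I reckon it should add 8.7 points, for a total of 42.7%.

The forecast, by contrast, gave 37% (range 34% to 41%), named cedar as best with 49% after it and 37.5% after maple, and held: “So the flask is already at equilibrium.”

The flask gives 35.0%; the best remedy is maple, gaining 7.9 points and reaching 42.9%, while cedar ends at 35.3%.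

    free catalyst + left-handed substrate ⇌ catalyst intermediate A (K = 85.0 /M, k = 38.0 /M/s, Ea = 37.0 kJ/mol, ΔH = −12.0 kJ/mol)
    free catalyst + right-handed substrate ⇌ catalyst intermediate B (K = 120 /M, k = 17.0 /M/s, Ea = 38.0 kJ/mol, ΔH = −24.0 kJ/mol)
    reagent + catalyst intermediate A → free catalyst + left-handed product (k = 1.60 /M/s, Ea = 52.0 kJ/mol)
    reagent + catalyst intermediate B → free catalyst + right-handed product (k = 0.730 /M/s, Ea = 62.0 kJ/mol)
    reagent + free catalyst → spent catalyst (k = 0.00120 /M/s, Ea = 54.0 kJ/mol)
    reagent → decomposition product (k = 4.00 × 10⁻⁸ /s, Ea = 113 kJ/mol)
    left-handed substrate ⇌ right-handed substrate (k = 1.60 × 10⁻⁵ /s, Ea = 104 kJ/mol)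
    (constants at 20 °C)

At 8.00 d the red flask holds spent catalyst at 98.4% of the catalyst charged beside reagent at 40.7% of its own charge, and half of the passing of free catalyst and left-handed substrate into catalyst intermediate A up to then was done by 0.757 d. The reach reckoned 42.0% of the racemate unreacted, and the red flask has 42% of each hand left. In the same flask with 0.800 equiv of reagent, the reach asks 58.0% of the racemate to react, more than the 40.0% that reagent can serve, so I take reagent as the limiting reagent there and expect left-handed product near 23.4% at the asked time. Computed, that neighbour gives 22.6%, with reagent at 6.0% of its own charge and spent catalyst at 51.0% of the catalyst charged.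

The runs were computed with made-up constants; scatter was added.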